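**Retrosynthetic overview**
1. Ring letters: A is the biaryl ring with OH para to the biaryl bond, B the ring with OH and OAr, C the para-phenylene, D the biaryl ring with OH ortho to the biaryl bond. The target comes from BBr3 O-demethylation and hydrogenation of a 16-membered macrocyclic stilbene (CH=CH between rings A and B).
2. The macrocycle comes from an open-chain 2-(4-methoxyphenyl)phenol with a vinyl group on ring B, by phenol-directed dehydrogenative Heck closure of the ring A–CH bond. The structural feature used: before bridging, ring A is a plain 4-methoxyphenyl group whose two ortho C–H bonds (C2'/C6') are equivalent and face the ring D hydroxyl (on the carbon next to the biaryl carbon), so an O-bound metal reaches either through a six-membered metallacycle and ring A needs no halogen.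
3. The open-chain precursor comes from vinylation of a ring B bromide. The saturated D–C bridge comes from Wittig olefination and diimide reduction between the A–D biaryl aldehyde (Suzuki coupling) and the B–C phosphonium salt (SNAr diaryl ether).
4. Ring order: all four benzene rings are bought; the macrocycle is the only ring formed and is closed in step 8.

Key step: step 8

Remark: the target SMILES defines no stereo element, so the biaryl axis is treated as configurationally unspecified; ring B is taken from 5-bromo-2-methoxyphenol so that its vinyl group can be installed after the diimide reduction.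

**Route**

Step 1
Reactants: 1 2-bromo-3-hydroxybenzaldehyde; 2 4-methoxyphenylboronic acid
Product: 3 3-hydroxy-2-(4-methoxyphenyl)benzaldehyde
Conditions: Pd(OAc)2 (2 mol %), SPhos (4 mol %), K3PO4, toluene/H2O, 90 °C
Reagents that add atoms: none
Why: Suzuki–Miyaura coupling; the ortho formyl group speeds oxidative addition of zerovalent palladium into the C–Br bond, the SPhos ligand copes with the two ortho substituents and the phenoxide, and the unhindered boronic acid transmetalates readily.

Step 2
Reactants: 4 5-bromo-2-methoxyphenol; 5 4-fluorobenzaldehyde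
Product: 6 4-(5-bromo-2-methoxyphenoxy)benzaldehyde
Conditions: K2CO3, DMF, 120 °C
Reagents that add atoms: none
Why: Nucleophilic aromatic substitution (SNAr); the para formyl group activates the fluoride towards the phenoxide, and the aryl bromide is inert without a metal catalyst.

Step 3
Reactants: 6 4-(5-bromo-2-methoxyphenoxy)benzaldehyde
Product: 7 [4-(5-bromo-2-methoxyphenoxy)phenyl]methanol
Conditions: NaBH4, MeOH/THF, 0 °C
Reagents that add atoms: none
Why: Borohydride reduction of an aryl aldehyde; no other group in the molecule is reducible under these conditions.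

Step 4
Reactants: 7 [4-(5-bromo-2-methoxyphenoxy)phenyl]methanol
Product: 8 [4-(5-bromo-2-methoxyphenoxy)benzyl]triphenylphosphonium bromide
Conditions: PPh3·HBr, MeCN, reflux
Reagents that add atoms: triphenylphosphine hydrobromide, Br.c1ccc(cc1)P(c1ccccc1)c1ccccc1
Why: Direct phosphonium salt formation from a benzylic alcohol; protonation and loss of water are assisted by the para aryloxy group, and PPh3 captures the benzylic electrophile.

Step 5
Reactants: 8 [4-(5-bromo-2-methoxyphenoxy)benzyl]triphenylphosphonium bromide; 3 3-hydroxy-2-(4-methoxyphenyl)benzaldehyde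
Product: 10 3-[2-[4-(5-bromo-2-methoxyphenoxy)phenyl]ethenyl]-2-(4-methoxyphenyl)phenol (E/Z mixture), via benzylidene phosphorane 9 (not isolated)
Conditions: 8 (1.3 equiv), KOtBu (2.4 equiv), THF, 0 °C; then 3, 0 °C to rt; aq. NH4Cl
Reagents that add atoms: none
Why: Wittig olefination with a semi-stabilised ylide; the extra base holds the phenol of 3 as its phenoxide, which is meta to the formyl group and so does not deactivate it by conjugation, and the alkene geometry is irrelevant because the double bond is reduced in step 6.

Step 6
Reactants: 10 3-[2-[4-(5-bromo-2-methoxyphenoxy)phenyl]ethenyl]-2-(4-methoxyphenyl)phenol (E/Z mixture)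
Product: 11 3-[2-[4-(5-bromo-2-methoxyphenoxy)phenyl]ethyl]-2-(4-methoxyphenyl)phenol
Conditions: TsNHNH2 (excess, in portions), NaOAc, THF/H2O, reflux
Reagents that add atoms: none
Why: Diimide reduction; HN=NH generated in the flask transfers H2 to the C=C bond in a concerted syn fashion and leaves the C–Br bond that hydrogenation over a palladium catalyst would cleave.

Step 7
Reactants: 11 3-[2-[4-(5-bromo-2-methoxyphenoxy)phenyl]ethyl]-2-(4-methoxyphenyl)phenol
Product: 12 3-[2-[4-(5-ethenyl-2-methoxyphenoxy)phenyl]ethyl]-2-(4-methoxyphenyl)phenol
Conditions: potassium vinyltrifluoroborate, PdCl2(dppf) (5 mol %), Cs2CO3, THF/H2O, 80 °C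
Reagents that add atoms: potassium vinyltrifluoroborate, C=C[B-](F)(F)F.[K+]
Why: Suzuki–Miyaura vinylation of an aryl bromide with a vinyltrifluoroborate; the free phenol is tolerated as its cesium salt and the molecule holds no second halide.

Step 8
Reactants: 12 3-[2-[4-(5-ethenyl-2-methoxyphenoxy)phenyl]ethyl]-2-(4-methoxyphenyl)phenol
Product: 13 macrocyclic E-stilbene (16-membered ring; CH=CH between rings A and B; OMe on rings A and B; free OH on ring D)
Conditions: [Cp*RhCl2]2 (5 mol %), Cu(OAc)2 (2.2 equiv), DMF, 100 °C, argon, syringe-pump addition of 12 to a final 2 mM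
Reagents that add atoms: none
Why: Proposed new method: ligand exchange gives a rhodium phenoxide at the ring D oxygen, acetate-assisted metalation of an ortho C–H bond of ring A gives a six-membered rhodacycle (O, two ring D carbons, two ring A carbons, trivalent rhodium), the tethered vinyl group of ring B inserts into the Rh–aryl bond with the aryl carbon going to the terminal CH2 and rhodium to the benzylic carbon, syn β-hydride elimination releases the stilbene, and Cu(OAc)2 returns monovalent rhodium to the trivalent state. The closest known reaction type is the intermolecular hydroxyl-directed oxidative C–H olefination of 2-arylphenols with styrenes or acrylates under [Cp*RhCl2]2/Cu(OAc)2 or Pd(OAc)2 catalysis; its use as a ring closure is the untested part. The 16-membered macrocycle is closed in the endo mode (both alkene carbons become ring members) and no stereocentre is formed; the E alkene is expected, but since the CH2 next to ring A offers two β-hydrogens the Z isomer may form if the ring prefers it, and either is saturated in step 9. Site selectivity needs only the single free phenol, because the two ortho C–H bonds of ring A are interchanged by rotation about the biaryl bond and the ether oxygens bind Cp*Rh too weakly to direct it elsewhere. Linear insertion is secured by the polarity of the styrene (metal at the benzylic carbon), and ring closure is favoured over intermolecular coupling by slow addition at high dilution; the D–C bridge is already saturated, so the aryl rhodium species has no second alkene within reach. Oxidative cyclization of the phenol onto the new alkene is disfavoured because the stilbene is not a Michael acceptor and Cu(OAc)2 under argon is the only oxidant.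

Step 9
Reactants: 13 macrocyclic E-stilbene (16-membered ring; OMe on rings A and B; free OH on ring D)
Product: 14 dimethyl ether of the target (macrocyclic bis-bibenzyl; OMe on rings A and B; free OH on ring D)
Conditions: H2 (1 atm), palladium on carbon (10% Pd/C), EtOAc/MeOH, rt
Reagents that add atoms: none
Why: Heterogeneous catalytic hydrogenation of a disubstituted stilbene; the aryl ethers and the phenol are untouched and there is no benzylic C–O bond to hydrogenolyse.

Step 10
Reactants: 14 dimethyl ether of the target
Product: 15 target
Conditions: BBr3 (6 equiv), CH2Cl2, −78 °C to rt; then H2O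
Reagents that add atoms: none
Why: Lewis acid demethylation of aryl methyl ethers; BBr3 binds the methoxy oxygens and bromide attacks the methyl groups, while the diaryl ether offers no sp3 carbon for attack and should survive.

**Compound list**
1 | 2-bromo-3-hydroxybenzaldehyde | O=Cc1cccc(O)c1Br | starting material
2 | 4-methoxyphenylboronic acid | COc1ccc(B(O)O)cc1 | starting material
3 | 3-hydroxy-2-(4-methoxyphenyl)benzaldehyde | COc1ccc(cc1)-c1c(O)cccc1C=O | intermediate
4 | 5-bromo-2-methoxyphenol | COc1ccc(Br)cc1O | starting material
5 | 4-fluorobenzaldehyde | O=Cc1ccc(F)cc1 | starting material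
6 | 4-(5-bromo-2-methoxyphenoxy)benzaldehyde | COc1ccc(Br)cc1Oc1ccc(C=O)cc1 | intermediate
7 | [4-(5-bromo-2-methoxyphenoxy)phenyl]methanol | COc1ccc(Br)cc1Oc1ccc(CO)cc1 | intermediate
8 | [4-(5-bromo-2-methoxyphenoxy)benzyl]triphenylphosphonium bromide | COc1ccc(Br)cc1Oc1ccc(C[P+](c2ccccc2)(c2ccccc2)c2ccccc2)cc1.[Br-] | intermediate
9 | 4-(5-bromo-2-methoxyphenoxy)benzylidene triphenylphosphorane | COc1ccc(Br)cc1Oc1ccc(C=P(c2ccccc2)(c2ccccc2)c2ccccc2)cc1 | intermediate (not isolated)
10 | 3-[2-[4-(5-bromo-2-methoxyphenoxy)phenyl]ethenyl]-2-(4-methoxyphenyl)phenol, E/Z mixture (geometry not defined) | COc1ccc(cc1)-c1c(O)cccc1C=Cc1ccc(cc1)Oc1cc(Br)ccc1OC | intermediate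
11 | 3-[2-[4-(5-bromo-2-methoxyphenoxy)phenyl]ethyl]-2-(4-methoxyphenyl)phenol | COc1ccc(cc1)-c1c(O)cccc1CCc1ccc(cc1)Oc1cc(Br)ccc1OC | intermediate
12 | 3-[2-[4-(5-ethenyl-2-methoxyphenoxy)phenyl]ethyl]-2-(4-methoxyphenyl)phenol (key step precursor) | COc1ccc(cc1)-c1c(O)cccc1CCc1ccc(cc1)Oc1cc(C=C)ccc1OC | intermediate
13 | macrocyclic E-stilbene, OMe on rings A and B, free OH on ring D (key step product) | COc1ccc2c(c1)/C=C/c1ccc(OC)c(c1)Oc1ccc(cc1)CCc1cccc(O)c1-2 | intermediate
14 | dimethyl ether of the target (OMe on rings A and B, free OH on ring D) | COc1ccc2c(c1)CCc1ccc(OC)c(c1)Oc1ccc(cc1)CCc1cccc(O)c1-2 | intermediate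
15 | target | Oc1ccc2c(c1)CCc1ccc(O)c(c1)Oc1ccc(cc1)CCc1cccc(O)c1-2 | target

**Step count**
Total: 10 steps. Longest linear sequence: 9 steps (steps 2 to 10, from 4 and 5).

**Steps most likely to fail**

1. Step 8. The catalytic cycle may stall at the rhodium phenoxide, the copper salt may oxidise the phenol, or intermolecular olefination may give oligomers instead of the ring. Fallback: the same ring A–CH bond is made by a conventional Mizoroki–Heck macrocyclization, with a halogen placed on ring A beforehand and the phenol masked (a free 2'-chloro-2-hydroxybiaryl could close to a dibenzofuran under palladium catalysis). It sets out from 1. MOMCl and i-Pr2NEt should give 2-bromo-3-(methoxymethoxy)benzaldehyde F1. Suzuki–Miyaura coupling with commercial (2-chloro-4-methoxyphenyl)boronic acid (COc1ccc(B(O)O)c(Cl)c1; Pd(PPh3)4, Na2CO3, DME/H2O, the C–Br bond reacting before the C–Cl bond) should give 2-(2-chloro-4-methoxyphenyl)-3-(methoxymethoxy)benzaldehyde F2. Wittig reaction with ylide 9 should give the chloro bromo stilbene MOM ether F3, and diimide reduction the chloro bromo bibenzyl MOM ether F4. Vinylation of the ring B bromide as in step 7, which leaves the aryl chloride alone, should give the chloro styrene MOM ether F5. Heck ring closure (Pd2(dba)3, [HP(t-Bu)3]BF4, Cy2NMe, dioxane, 100 °C, 2 mM) should give the macrocyclic stilbene MOM ether F6. HCl in MeOH/THF then removes the MOM group, and the route is rejoined at 13.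

2. Step 5. The phenoxide of 3 may precipitate or protonate the ylide, so the hindered aldehyde is olefinated incompletely. Fallback: the phenol is masked so that the aldehyde partner is neutral. It sets out from 3. MOMCl and i-Pr2NEt in CH2Cl2 should give 3-(methoxymethoxy)-2-(4-methoxyphenyl)benzaldehyde F7. Wittig reaction with ylide 9 (one equivalent of base) should give the bromo stilbene MOM ether F8. HCl in MeOH/THF at 50 °C cleaves the acetal, and the route is rejoined at 10.

3. Step 7. The new electron-rich styrene may be consumed by Heck coupling with unreacted aryl bromide, or the bromide may be lost by protodebromination. Fallback: the vinyl group is built from an aldehyde instead of by cross-coupling. It sets out from 11. Deprotonation with NaH, bromine–lithium exchange with t-BuLi at −78 °C and quenching with DMF should give 3-[4-[2-[3-hydroxy-2-(4-methoxyphenyl)phenyl]ethyl]phenoxy]-4-methoxybenzaldehyde F9. Methylenation with excess Ph3P=CH2 (from MePPh3Br and KOtBu, THF) rejoins the route at 12.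

**Further compounds**
F1 | step 8 | 2-bromo-3-(methoxymethoxy)benzaldehyde | COCOc1cccc(C=O)c1Br
F2 | step 8 | 2-(2-chloro-4-methoxyphenyl)-3-(methoxymethoxy)benzaldehyde | COCOc1cccc(C=O)c1-c1ccc(OC)cc1Cl
F3 | step 8 | chloro bromo stilbene MOM ether (E/Z mixture, geometry not defined) | COCOc1cccc(C=Cc2ccc(Oc3cc(Br)ccc3OC)cc2)c1-c1ccc(OC)cc1Cl
F4 | step 8 | chloro bromo bibenzyl MOM ether | COCOc1cccc(CCc2ccc(Oc3cc(Br)ccc3OC)cc2)c1-c1ccc(OC)cc1Cl
F5 | step 8 | chloro styrene MOM ether | COCOc1cccc(CCc2ccc(Oc3cc(C=C)ccc3OC)cc2)c1-c1ccc(OC)cc1Cl
F6 | step 8 | macrocyclic E-stilbene MOM ether | COCOc1cccc2c1-c1ccc(OC)cc1/C=C/c1ccc(OC)c(c1)Oc1ccc(cc1)CC2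
F7 | step 5 | 3-(methoxymethoxy)-2-(4-methoxyphenyl)benzaldehyde | COCOc1cccc(C=O)c1-c1ccc(OC)cc1
F8 | step 5 | bromo stilbene MOM ether (E/Z mixture, geometry not defined) | COCOc1cccc(C=Cc2ccc(Oc3cc(Br)ccc3OC)cc2)c1-c1ccc(OC)cc1
F9 | step 7 | 3-[4-[2-[3-hydroxy-2-(4-methoxyphenyl)phenyl]ethyl]phenoxy]-4-methoxybenzaldehyde | COc1ccc(cc1)-c1c(O)cccc1CCc1ccc(cc1)Oc1cc(C=O)ccc1OC
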